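## Structural features

Confluentic acid is a depside: two benzene rings joined by one aryl ester, in which the carbonyl carbon on C1 of ring A esterifies the C4 oxygen of ring B. Ring A carries a free hydroxyl on C2 (hydrogen-bonded to the ester carbonyl), a methoxy group on C4 and a 2-oxoheptyl arm (CH2–CO–C5H11) on C6; ring B carries a free carboxylic acid on C1, flanked by a methoxy group on C2 and a pentyl chain on C6. The molecule has no stereocentre and no ring beyond the two arenes, so no stereochemical question arises. The fragile groups are three: the depside ester (a phenol-derived, activated ester that bases and nucleophiles cleave), the arm ketone (its enol oxygen can attack the depside carbonyl and expel ring B as a phenoxide, giving an isocoumarin), and the ring B acid (doubly ortho-substituted, so prone to decarboxylation in hot acid). The real difficulty is the ester, which joins a benzoic acid with two ortho substituents to a weakly nucleophilic phenol, together with the need to end with different oxygens on each ring (free C2–OH and C4–OMe on ring A; C2–OMe and acylated C4–O on ring B). The key step exploits the fact that ring A has the ester carbonyl on C1 and the benzylic carbon of the arm on the neighbouring C6. This is the 1,2-pattern left when an aryne is inserted into the CH2–C(=O) bond of a malonate, and the C2 oxygen beside C1 can steer the aryne so that the carbonyl lands on C1 and the CH2 on C6.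

## Logic of the disconnections

27 ⇒ 26. The two benzyl–oxygen bonds are cut, one on the C2 oxygen of ring A and one on the ring B carboxyl. Both fall to the same neutral reagent, so the phenol and the acid stay masked through every earlier step that uses a base, an acylating agent or an organometal. Nothing acidic or basic then touches the ketone–ester pair once it exists. The forward step must spare the aliphatic ketone and the aryl ester of 26 under hydrogen on palladium.

26 ⇒ 23 + 24 (through 25). The bond between the arm carbonyl and its pentyl chain is cut. The arm becomes the arylacetic acid 23, the oxidation level that the key step delivers, and the five-carbon chain becomes the separate reagent 24. The forward step must acylate 24 at the activated carboxyl of 25 only and without base, because the benzylic CH2 of 25 is acidic and the neighbouring aryl ester is electrophilic.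

23 ⇒ 22. The tert-butyl–oxygen bond of the arylacetate is cut. The tert-butyl group serves the key step, where it makes this ester the poorer acyl acceptor, and it is the one ester of 22 that acid removes while the benzyl ester, benzyl ether and aryl ester stay. The forward step must be brief so that the electron-rich rings are not alkylated.

22 ⇒ 19 + 10 (through 20 and 21). Two bonds on ring A are cut at once: C6–CH2 and C1–C(=O). Both carbons then belong to one malonate unit in 10, whose aryl ester already holds the depside C–O bond, and ring A shrinks to 19. The hindered ester, the arm carbon and their 1,2-relationship are thus set in one operation from two pieces of similar size, and no doubly ortho-substituted acid has to be esterified. The forward step makes three demands: addition to 20 must put carbon on C6 and the carbanion on C1, the carbanion must choose the aryl ester over the tert-butyl ester, and 21 must open by C–C cleavage faster than 10 loses its phenoxide.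

10 ⇒ 8 + 9. The malonyl C(=O)–O bond is cut, giving a ring B phenol and an unhindered malonic half-ester. This is the easiest place to form the future depside C–O bond. The forward acylation must avoid any base strong enough to turn the aryl malonate into a ketene.

8 ⇒ 7 ⇒ 6 ⇒ 5. The allyl–oxygen bond on C4, the benzyl–oxygen bond of the ester and one C–O bond of the carboxyl (back to the aldehyde) are cut in turn. The allyl group is needed because C4–OH is the more reactive phenol and must be blocked while C2–OH is methylated; it is removed by zerovalent palladium without touching the benzyl ester. The forward steps require an oxidation that spares an alkene and an electron-rich ring, and an esterification that does not pass through a hindered acyl substitution.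

5 ⇒ 4 ⇒ 3. The methyl–oxygen bond on C2 and the allyl–oxygen bond on C4 are cut. In 3 the two hydroxyls differ because C2–OH is chelated to the aldehyde, so the forward sequence can alkylate C4–OH first with a weak base and C2–OH second with a stronger one.

3 ⇒ 1 (through 2). The ring–CHO bond is cut, leading to the commercial resorcinol 1. The forward formylation must enter para to one hydroxyl and ortho to the other, not between the two hydroxyls.

19 ⇒ 18 ⇒ 17. The sulfur–oxygen bond of the triflate and the benzyl–oxygen bond are cut, giving the symmetrical diol 17. Benzylation must come before triflation, because a free phenoxide beside silicon and triflate would release the aryne prematurely. The forward monobenzylation of two equivalent hydroxyls is the price paid for the symmetry.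

17 ⇒ 16 ⇒ 12 ⇒ 11 (through 13, 14, 15). The two carbamate C–O bonds and the C2–silicon bond are cut, leading to the commercial 11. Two carbamate groups flanking C2 make that position the unique site of metalation, which fixes the silicon between the two oxygens. The forward steps require a metalation without carbamoyl migration and a carbamate cleavage mild enough to keep the very electron-rich aryl–silicon bond.

## Other disconnections considered

Alternative 1: The cut is the depside C(=O)–O bond together with the C1–C6 bond of ring A, so ring A is built from an open chain. In the forward step, heating 2,2-dimethyl-6-[2,4-dioxo-5-(2-pentyl-1,3-dioxolan-2-yl)pentyl]-4H-1,3-dioxin-4-one A1 expels acetone and gives the acylketene A2. Phenol 8 captures A2 as the triketo aryl ester A3, and Cs2CO3 then closes ring A by aldol attack of C1 on the C6 carbonyl and loss of water, giving the resorcylate depside A4. In favour: every event has a close analogue in dioxinone-based resorcylate synthesis; the ester is made from a ketene, so no hindered acid is esterified, which is equal to the chosen plan; ring A arrives with C2–OH already free. Against: A4 has two free hydroxyls, so C4–OH must be methylated selectively afterwards (feasible, since C2–OH is chelated, but it is a late differentiation). The arm ketone must travel as a dioxolane so that it stays out of the aldol, and its acidic removal next to a free ortho-hydroxy depside invites isocoumarin formation. A3 is an aryl ester of a polyketo acid, so under Cs2CO3 closure through oxygen to a pyrone with loss of the ring B phenoxide competes with the aldol. Comparison: on mechanism this alternative is the better one, because nothing in it goes beyond known reaction types. On structure the chosen plan is better, because the C2/C4 oxygen pattern is fixed before ring A meets ring B and no acid-labile ketal is needed. On step economy the two are about equal: three steps after A4 (methylation, ketal removal, hydrogenolysis), and a five- to six-step preparation of A1.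

Alternative 2: The cut is at both bonds of the depside carbonyl carbon, which is supplied as carbon monoxide. In the forward step, zerovalent palladium formed from Pd(OAc)2 and Xantphos inserts into the C–I bond of 2-{[3,5-bis(benzyloxy)-2-iodophenyl]methyl}-2-pentyl-1,3-dioxolane A5. Carbon monoxide inserts, and the phenoxide of tert-butyl 4-hydroxy-2-methoxy-6-pentylbenzoate A6 attacks the aroyl–palladium bond to give the depside A7. In favour: it is the most convergent plan, joining the two finished halves A5 and A6; the reaction class is known for aryl iodides and phenols, and no hindered acid is esterified. On convergence and precedent it is better than the chosen plan. Against: the iodide A5 has two ortho substituents and the phenoxide of A6 is electron-poor, so capture of the hindered aroyl complex is slow; reduction of the iodide and direct C–O coupling without carbon monoxide can compete. A5 needs a regioselective iodination, and A6 needs a tert-butyl ester to be placed on a doubly ortho-substituted acid before its allyl ether is removed. The bis-benzyl pattern of A7 again postpones the C2/C4 differentiation to a late selective methylation, and the final acid step that removes the tert-butyl ester and the dioxolane exposes the ketone–depside pair to acid. Comparison: the number of steps after the key step is equal (three: hydrogenolysis, methylation, acidolysis), and the longest linear sequence is probably shorter. The chosen plan is preferred because its end game is neutral and its oxygen pattern needs no late selection.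

Alternative 3: The cut is at the C1–C2 and C5–C6 bonds of ring A. In the forward step, 1,3-bis(trimethylsilyloxy)cyclohexa-1,3-diene A8 adds to the triple bond of the aryl ynoate A9, with the nucleophilic diene terminus bonding to the β-carbon. The bicyclo[2.2.2]octadiene A10 then loses ethylene on further heating and leaves the aromatic bis-silyl ether A11. In favour: the regiochemistry follows from the polarity of both partners, and the Alder–Rickert route to resorcylates is a known reaction type, which is better than the chosen plan on precedent. A9 is made by acylating 8 with an unhindered ynoic acid, which is equal to the chosen plan in avoiding a hindered esterification. Against: ethylene loss from A10 needs a high temperature in the presence of an electrophilic aryl ynoate and an aryl ester. The propargylic CH2 of A9 can isomerise to an allene. A8 is moisture-sensitive. Desilylation of A11 again gives a 2,4-dihydroxy ring that needs selective methylation, followed by acidic ketal removal and hydrogenolysis. Comparison: the step count is similar to that of the chosen plan or one step longer. The alternative is worse on late oxygen differentiation, thermal stress and the acid step.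

Key step: step 13

Assumption: pentylzinc bromide 24 is taken as a commercial THF solution; it can otherwise be made from 1-bromopentane and zinc dust.

## Route

Step 1
Reactants: 1 olivetol (5-pentylbenzene-1,3-diol)
Product: 3 2,4-dihydroxy-6-pentylbenzaldehyde, via aryl iminium chloride 2 (not isolated)
Conditions: POCl3, DMF, 0 °C→rt; then H2O, 50 °C
Reagents that add atoms: N,N-dimethylformamide CN(C)C=O; water O
Why: Vilsmeier–Haack formylation; the chloroiminium ion should attack the ring carbon para to one hydroxyl and ortho to the other, the isomer from attack between the hydroxyls being the expected minor product, and hydrolysis of 2 gives the aldehyde.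

Step 2
Reactants: 3 2,4-dihydroxy-6-pentylbenzaldehyde
Product: 4 2-hydroxy-6-pentyl-4-(prop-2-en-1-yloxy)benzaldehyde
Conditions: allyl bromide (1.05 equiv), CsHCO3, MeCN, 60 °C
Reagents that add atoms: allyl bromide C=CCBr
Why: Williamson etherification; C2–OH is held in a hydrogen bond to the aldehyde and is less acidic, so the weak base should ionise and alkylate only C4–OH.

Step 3
Reactants: 4 2-hydroxy-6-pentyl-4-(prop-2-en-1-yloxy)benzaldehyde
Product: 5 2-methoxy-6-pentyl-4-(prop-2-en-1-yloxy)benzaldehyde
Conditions: MeI, K2CO3, DMF, 40 °C
Reagents that add atoms: iodomethane CI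
Why: Williamson methylation of the remaining chelated phenol with a stronger base and excess alkylating agent; no other nucleophilic site is present and the allyl ether does not rearrange at this temperature.

Step 4
Reactants: 5 2-methoxy-6-pentyl-4-(prop-2-en-1-yloxy)benzaldehyde
Product: 6 2-methoxy-6-pentyl-4-(prop-2-en-1-yloxy)benzoic acid
Conditions: NaClO2, NaH2PO4, 2-methyl-2-butene (large excess), t-BuOH/H2O, rt
Reagents that add atoms: sodium chlorite [Na+].[O-]Cl=O
Why: Pinnick oxidation; chlorous acid oxidises the hindered aldehyde without touching the allyl ether, and the excess trisubstituted alkene intercepts hypochlorous acid before it can chlorinate the electron-rich ring.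

Step 5
Reactants: 6 2-methoxy-6-pentyl-4-(prop-2-en-1-yloxy)benzoic acid
Product: 7 benzyl 2-methoxy-6-pentyl-4-(prop-2-en-1-yloxy)benzoate
Conditions: BnBr, K2CO3, DMF, rt
Reagents that add atoms: benzyl bromide BrCc1ccccc1
Why: SN2 alkylation of the carboxylate; the bond is formed at the benzylic carbon of the reagent, so the two ortho substituents that would block acyl substitution do not matter.

Step 6
Reactants: 7 benzyl 2-methoxy-6-pentyl-4-(prop-2-en-1-yloxy)benzoate
Product: 8 benzyl 4-hydroxy-2-methoxy-6-pentylbenzoate
Conditions: Pd(PPh3)4 (3 mol %), morpholine, THF, rt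
Reagents that add atoms: none
Why: Tsuji–Trost deallylation; zerovalent palladium ionises the allyl aryl ether to a π-allyl complex and the phenoxide, morpholine takes up the allyl group, and the hindered benzyl ester is inert to both.

Step 7
Reactants: 8 benzyl 4-hydroxy-2-methoxy-6-pentylbenzoate; 9 mono-tert-butyl malonate (3-tert-butoxy-3-oxopropanoic acid)
Product: 10 benzyl 4-[(3-tert-butoxy-3-oxopropanoyl)oxy]-2-methoxy-6-pentylbenzoate
Conditions: DCC, DMAP (5 mol %), CH2Cl2, 0 °C→rt
Reagents that add atoms: none
Why: Steglich esterification; the unhindered malonic half-ester acylates the phenol readily, and the near-neutral medium at low temperature keeps the base-sensitive aryl malonate intact.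

Step 8
Reactants: 11 5-methoxyresorcinol (5-methoxybenzene-1,3-diol)
Product: 12 5-methoxy-1,3-phenylene bis(propan-2-ylcarbamate)
Conditions: i-PrNCO (2.3 equiv), Et3N (20 mol %), CH2Cl2, rt
Reagents that add atoms: isopropyl isocyanate CC(C)N=C=O
Why: amine-catalysed addition of both phenols to the isocyanate (carbamoylation); the N-isopropyl carbamate is chosen because it directs metalation strongly and can later be removed without acid.

Step 9
Reactants: 12 5-methoxy-1,3-phenylene bis(propan-2-ylcarbamate)
Product: 16 5-methoxy-2-(trimethylsilyl)-1,3-phenylene bis(propan-2-ylcarbamate), via bis(N-silyl) carbamate 13 (not isolated), via C2 aryllithium 14 (not isolated), via bis(N-silyl) C2 silane 15 (not isolated)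
Conditions: TBSOTf (2.2 equiv), TMEDA, Et2O, 0 °C→rt; n-BuLi (3.5 equiv), TMEDA, −78 °C; TMSCl, −78 °C→rt; aq. NaHSO4
Reagents that add atoms: chlorotrimethylsilane C[Si](C)(C)Cl
Why: directed ortho-metalation; both N–H groups are masked in the flask as N-silyl groups, the C2 proton between the two carbamate oxygens is the most acidic and the best coordinated so lithiation should occur there, and the silyl chloride quench followed by aqueous cleavage of the N–Si bonds gives 16.

Step 10
Reactants: 16 5-methoxy-2-(trimethylsilyl)-1,3-phenylene bis(propan-2-ylcarbamate)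
Product: 17 5-methoxy-2-(trimethylsilyl)benzene-1,3-diol
Conditions: Et2NH (excess), DBU, MeCN, 40 °C; pH 7 phosphate buffer work-up; used without chromatography
Reagents that add atoms: none
Why: E1cB cleavage of the N-monosubstituted carbamates; DBU removes the N–H proton, the phenoxide leaves, the isocyanate is trapped by diethylamine as a urea, and the acid-free medium protects the electron-rich aryl–silicon bond from protodesilylation.

Step 11
Reactants: 17 5-methoxy-2-(trimethylsilyl)benzene-1,3-diol
Product: 18 3-(benzyloxy)-5-methoxy-2-(trimethylsilyl)phenol
Conditions: BnBr (1.0 equiv), K2CO3, acetone, rt; unreacted 17 recovered and recycled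
Reagents that add atoms: benzyl bromide BrCc1ccccc1
Why: Williamson monobenzylation of a symmetrical diol with one equivalent of halide; a statistical mixture is expected, possibly improved because the first benzyl ether pushes the silyl group toward the second hydroxyl, and 18 is separated from diol and bis-ether.

Step 12
Reactants: 18 3-(benzyloxy)-5-methoxy-2-(trimethylsilyl)phenol
Product: 19 3-(benzyloxy)-5-methoxy-2-(trimethylsilyl)phenyl trifluoromethanesulfonate
Conditions: PhNTf2, DBU, MeCN, rt
Reagents that add atoms: N-phenylbis(trifluoromethanesulfonimide) O=S(=O)(N(c1ccccc1)S(=O)(=O)C(F)(F)F)C(F)(F)F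
Why: O-sulfonylation of the phenoxide by triflyl transfer from the imide; the medium stays basic, so the aryl–silicon bond is not exposed to acid, and no free hydroxyl remains that could trigger silyl migration.

Step 13
Reactants: 19 3-(benzyloxy)-5-methoxy-2-(trimethylsilyl)phenyl trifluoromethanesulfonate; 10 benzyl 4-[(3-tert-butoxy-3-oxopropanoyl)oxy]-2-methoxy-6-pentylbenzoate
Product: 22 benzyl 4-({2-(benzyloxy)-6-(2-tert-butoxy-2-oxoethyl)-4-methoxybenzoyl}oxy)-2-methoxy-6-pentylbenzoate, via 3-(benzyloxy)-5-methoxybenzyne 20 (not isolated), via caesium benzocyclobutenoxide 21 (not isolated)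
Conditions: CsF (3 equiv), MeCN, 40 °C; 19 (1.3 equiv) added in three portions
Reagents that add atoms: none
Why: Proposed new method: fluoride attacks silicon in 19 and triflate leaves, giving aryne 20, while CsF also deprotonates the malonate CH2 of 10. The aryne is distorted by the inductively withdrawing benzyloxy group, so the malonate carbanion adds at the carbon remote from that group (ring A C6, new C6–CH bond) and the aryl carbanion develops on C1, next to the oxygen that stabilises it. This carbanion adds to the aryl ester carbonyl, which is less hindered and more electrophilic than the tert-butyl ester, to give the four-membered alkoxide 21 (a transient 4-exo-trig closure; no ring remains in the product). Strain-driven cleavage of the former malonate C–C bond in 21 releases the tert-butyl ester enolate and leaves the aryloxycarbonyl group on C1 (new C1–C(=O) bond), and protonation by unreacted 10 gives 22 and carries the chain. If 21 instead expels the ring B phenoxide, re-addition of that phenoxide to the benzocyclobutenone carbonyl and the same C–C cleavage lead to 22 as well. The closest known reaction type is the fluoride-mediated insertion of arynes, 3-alkoxy and 3,5-dialkoxy arynes included, into the C–C σ bond of dialkyl malonates and β-keto esters (acyl-alkylation); an aryl ester has not served there as the migrating acyl group. No stereocentre is formed. The step needs regioselective addition to 20 (secured by the C2 benzyloxy group beside the triple bond, the C4 methoxy group having only a weak remote effect) and attack on the aryl ester rather than the tert-butyl ester (secured by electrophilicity and bulk), and it must outrun loss of phenoxide from the enolate of 10 to a ketene, which is why a moderate temperature and portionwise addition of 19 are chosen.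

Step 14
Reactants: 22 benzyl 4-({2-(benzyloxy)-6-(2-tert-butoxy-2-oxoethyl)-4-methoxybenzoyl}oxy)-2-methoxy-6-pentylbenzoate
Product: 23 [3-(benzyloxy)-2-({4-[(benzyloxy)carbonyl]-3-methoxy-5-pentylphenoxy}carbonyl)-5-methoxyphenyl]acetic acid
Conditions: TFA/CH2Cl2 (1:4), 0 °C→rt; evaporate with toluene
Reagents that add atoms: none
Why: acidolysis of the tert-butyl ester through the tert-butyl cation, lost as isobutene; the benzyl ester, the benzyl ether and the hindered aryl ester should survive a short exposure to dilute TFA, and no base is used that could close the acid onto the depside carbonyl.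

Step 15
Reactants: 23 [3-(benzyloxy)-2-({4-[(benzyloxy)carbonyl]-3-methoxy-5-pentylphenoxy}carbonyl)-5-methoxyphenyl]acetic acid; 24 pentylzinc bromide
Product: 26 benzyl 4-{[2-(benzyloxy)-4-methoxy-6-(2-oxoheptyl)benzoyl]oxy}-2-methoxy-6-pentylbenzoate, via arylacetyl chloride 25 (not isolated)
Conditions: (COCl)2, DMF (cat.), CH2Cl2, 0 °C→rt, evaporate; then 24 (1.3 equiv), Pd(PPh3)4 (5 mol %), THF, 0 °C→rt
Reagents that add atoms: none
Why: acid chloride formation through the chloroiminium species from DMF and oxalyl chloride, then Negishi acylation (oxidative addition of zerovalent palladium into the C–Cl bond, transmetalation from zinc, reductive elimination); the organozinc is neither basic nor nucleophilic enough to touch the esters or the acidic benzylic CH2, and it cannot add to the ketone formed.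

Step 16
Reactants: 26 benzyl 4-{[2-(benzyloxy)-4-methoxy-6-(2-oxoheptyl)benzoyl]oxy}-2-methoxy-6-pentylbenzoate
Product: 27 confluentic acid (4-{[2-hydroxy-4-methoxy-6-(2-oxoheptyl)benzoyl]oxy}-2-methoxy-6-pentylbenzoic acid)
Conditions: H2 (1 atm), 10 % Pd/C, EtOAc, rt
Reagents that add atoms: none
Why: hydrogenolysis of the benzyl ether and the benzyl ester in one operation; the medium is neutral and aprotic, the ketone is aliphatic and not benzylic, and the aryl ester is not reduced, so the ketone–depside pair should not lactonise.

## Compound list

1 | olivetol (5-pentylbenzene-1,3-diol) | CCCCCc1cc(O)cc(O)c1 | starting material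
2 | N-[(2,4-dihydroxy-6-pentylphenyl)methylidene]-N-methylmethanaminium chloride | CCCCCc1cc(O)cc(O)c1C=[N+](C)C.[Cl-] | intermediate
3 | 2,4-dihydroxy-6-pentylbenzaldehyde | CCCCCc1cc(O)cc(O)c1C=O | intermediate
4 | 2-hydroxy-6-pentyl-4-(prop-2-en-1-yloxy)benzaldehyde | CCCCCc1cc(OCC=C)cc(O)c1C=O | intermediate
5 | 2-methoxy-6-pentyl-4-(prop-2-en-1-yloxy)benzaldehyde | CCCCCc1cc(OCC=C)cc(OC)c1C=O | intermediate
6 | 2-methoxy-6-pentyl-4-(prop-2-en-1-yloxy)benzoic acid | CCCCCc1cc(OCC=C)cc(OC)c1C(=O)O | intermediate
7 | benzyl 2-methoxy-6-pentyl-4-(prop-2-en-1-yloxy)benzoate | CCCCCc1cc(OCC=C)cc(OC)c1C(=O)OCc1ccccc1 | intermediate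
8 | benzyl 4-hydroxy-2-methoxy-6-pentylbenzoate | CCCCCc1cc(O)cc(OC)c1C(=O)OCc1ccccc1 | intermediate
9 | mono-tert-butyl malonate (3-tert-butoxy-3-oxopropanoic acid) | CC(C)(C)OC(=O)CC(=O)O | starting material
10 | benzyl 4-[(3-tert-butoxy-3-oxopropanoyl)oxy]-2-methoxy-6-pentylbenzoate | CCCCCc1cc(OC(=O)CC(=O)OC(C)(C)C)cc(OC)c1C(=O)OCc1ccccc1 | intermediate
11 | 5-methoxyresorcinol (5-methoxybenzene-1,3-diol) | COc1cc(O)cc(O)c1 | starting material
12 | 5-methoxy-1,3-phenylene bis(propan-2-ylcarbamate) | COc1cc(OC(=O)NC(C)C)cc(OC(=O)NC(C)C)c1 | intermediate
13 | 5-methoxy-1,3-phenylene bis[(tert-butyldimethylsilyl)(propan-2-yl)carbamate] | COc1cc(OC(=O)N(C(C)C)[Si](C)(C)C(C)(C)C)cc(OC(=O)N(C(C)C)[Si](C)(C)C(C)(C)C)c1 | intermediate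
14 | {2,6-bis[(tert-butyldimethylsilyl)(propan-2-yl)carbamoyloxy]-4-methoxyphenyl}lithium | COc1cc(OC(=O)N(C(C)C)[Si](C)(C)C(C)(C)C)c([Li])c(OC(=O)N(C(C)C)[Si](C)(C)C(C)(C)C)c1 | intermediate
15 | 5-methoxy-2-(trimethylsilyl)-1,3-phenylene bis[(tert-butyldimethylsilyl)(propan-2-yl)carbamate] | COc1cc(OC(=O)N(C(C)C)[Si](C)(C)C(C)(C)C)c([Si](C)(C)C)c(OC(=O)N(C(C)C)[Si](C)(C)C(C)(C)C)c1 | intermediate
16 | 5-methoxy-2-(trimethylsilyl)-1,3-phenylene bis(propan-2-ylcarbamate) | COc1cc(OC(=O)NC(C)C)c([Si](C)(C)C)c(OC(=O)NC(C)C)c1 | intermediate
17 | 5-methoxy-2-(trimethylsilyl)benzene-1,3-diol | COc1cc(O)c([Si](C)(C)C)c(O)c1 | intermediate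
18 | 3-(benzyloxy)-5-methoxy-2-(trimethylsilyl)phenol | COc1cc(O)c([Si](C)(C)C)c(OCc2ccccc2)c1 | intermediate
19 | 3-(benzyloxy)-5-methoxy-2-(trimethylsilyl)phenyl trifluoromethanesulfonate | COc1cc(OCc2ccccc2)c([Si](C)(C)C)c(OS(=O)(=O)C(F)(F)F)c1 | intermediate
20 | 3-(benzyloxy)-5-methoxybenzyne | COC1=CC#CC(OCc2ccccc2)=C1 | intermediate
21 | caesium 2-(benzyloxy)-8-{4-[(benzyloxy)carbonyl]-3-methoxy-5-pentylphenoxy}-7-(tert-butoxycarbonyl)-4-methoxybicyclo[4.2.0]octa-1,3,5-trien-8-olate (configuration at the two sp3 carbons immaterial) | COc1cc(OCc2ccccc2)c2c(c1)C(C(=O)OC(C)(C)C)C2([O-])Oc1cc(CCCCC)c(C(=O)OCc2ccccc2)c(OC)c1.[Cs+] | intermediate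
22 | benzyl 4-({2-(benzyloxy)-6-(2-tert-butoxy-2-oxoethyl)-4-methoxybenzoyl}oxy)-2-methoxy-6-pentylbenzoate | COc1cc(CC(=O)OC(C)(C)C)c(C(=O)Oc2cc(CCCCC)c(C(=O)OCc3ccccc3)c(OC)c2)c(OCc4ccccc4)c1 | intermediate
23 | [3-(benzyloxy)-2-({4-[(benzyloxy)carbonyl]-3-methoxy-5-pentylphenoxy}carbonyl)-5-methoxyphenyl]acetic acid | COc1cc(CC(=O)O)c(C(=O)Oc2cc(CCCCC)c(C(=O)OCc3ccccc3)c(OC)c2)c(OCc4ccccc4)c1 | intermediate
24 | pentylzinc bromide | CCCCC[Zn]Br | starting material
25 | benzyl 4-({2-(benzyloxy)-6-(2-chloro-2-oxoethyl)-4-methoxybenzoyl}oxy)-2-methoxy-6-pentylbenzoate | COc1cc(CC(=O)Cl)c(C(=O)Oc2cc(CCCCC)c(C(=O)OCc3ccccc3)c(OC)c2)c(OCc4ccccc4)c1 | intermediate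
26 | benzyl 4-{[2-(benzyloxy)-4-methoxy-6-(2-oxoheptyl)benzoyl]oxy}-2-methoxy-6-pentylbenzoate | CCCCCC(=O)Cc1cc(OC)cc(OCc2ccccc2)c1C(=O)Oc1cc(CCCCC)c(C(=O)OCc2ccccc2)c(OC)c1 | intermediate
27 | confluentic acid (4-{[2-hydroxy-4-methoxy-6-(2-oxoheptyl)benzoyl]oxy}-2-methoxy-6-pentylbenzoic acid) | CCCCCC(=O)Cc1cc(OC)cc(O)c1C(=O)Oc1cc(CCCCC)c(C(=O)O)c(OC)c1 | target

## Step count and least certain steps

Total step count: 16 (steps 1–7 for the malonate arm, steps 8–12 for the aryne precursor, step 13 to join them, steps 14–16 to finish). Longest linear sequence: 11 steps (1–7, then 13–16, from olivetol).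

**Step 13 (key step, the one step that goes beyond known chemistry).** The most likely failure is loss of the ring B phenoxide from the enolate of 10 to a ketene before the aryne arrives; the freed phenoxide would then be arylated on oxygen by 20. Also possible are protonation of the C1 carbanion before it reaches the ester carbonyl (plain α-arylation of the malonate) and a second arylation of 22 at its benzylic carbon. The fallback uses known chemistry only, sets out from 19 (with 9 and 8) and returns at 22. Acid 9 is alkylated on oxygen with allyl bromide and K2CO3 to give prop-2-en-1-yl tert-butyl malonate F1. The established fluoride-mediated insertion of 20 (from 19 and CsF in MeCN) into this dialkyl malonate, where the aryl carbanion should take the unhindered allyl ester, gives prop-2-en-1-yl 2-(benzyloxy)-6-(2-tert-butoxy-2-oxoethyl)-4-methoxybenzoate F2. Pd(PPh3)4 and morpholine free 2-(benzyloxy)-6-(2-tert-butoxy-2-oxoethyl)-4-methoxybenzoic acid F3. Carbodiimide esterification of F3 with phenol 8 (EDC·HCl, DMAP, CH2Cl2) gives 22. This costs three more steps and brings back the esterification of a doubly ortho-substituted acid, which is slow but is the classical way to depsides.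

**Step 9.** The bis-carbamate may not be silylated completely on nitrogen, in which case n-BuLi fragments a carbamate to isocyanate and phenoxide. A carbamoyl group may also migrate from oxygen to the lithiated carbon (anionic Fries rearrangement), or metalation may occur beside the methoxy group. The fallback sets out from 11 and returns at 19. Both hydroxyls are protected with MOMCl and i-Pr2NEt to give 1-methoxy-3,5-bis(methoxymethoxy)benzene F4. n-BuLi in THF lithiates between the two acetal oxygens, and 1,2-dibromotetrachloroethane gives 2-bromo-5-methoxy-1,3-bis(methoxymethoxy)benzene F5. HCl in methanol frees 2-bromo-5-methoxybenzene-1,3-diol F6, whose bromine is not acid-labile as the silyl group is. Monobenzylation as in step 11 gives 3-(benzyloxy)-2-bromo-5-methoxyphenol F7, and hexamethyldisilazane silylates the phenol to [3-(benzyloxy)-2-bromo-5-methoxyphenoxy]trimethylsilane F8. n-BuLi at −78 °C exchanges bromine for lithium and the silyl group moves from oxygen to carbon (retro-Brook rearrangement) to give lithium 3-(benzyloxy)-5-methoxy-2-(trimethylsilyl)phenolate F9, and Tf2O added to the same flask gives 19.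

**Step 11.** Over-alkylation to the bis-benzyl ether is inherent in a statistical reaction, and slow loss of the silyl group from the electron-rich phenoxide would add to it. The fallback sets out from 17 and returns at 19, bypassing 18. One equivalent of Tf2O with pyridine in CH2Cl2 at −78 °C should give mainly 3-hydroxy-5-methoxy-2-(trimethylsilyl)phenyl trifluoromethanesulfonate F10, because the first triflate lowers the nucleophilicity of the second hydroxyl. A Mitsunobu reaction (BnOH, PPh3, DIAD, THF, 0 °C) then benzylates that hydroxyl without a free base that could release the aryne.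

**Step 15.** At the acid chloride stage the carbonyl oxygen of the neighbouring depside may attack the acyl chloride (acyl transposition or loss of the ring B phenol), the arylacetyl chloride may lose HCl to a ketene, and the acylpalladium species may lose carbon monoxide. The fallback sets out from 23 and returns at 26. EtSH with EDC·HCl and DMAP converts 23 into the thioester benzyl 4-({2-(benzyloxy)-6-[2-(ethylsulfanyl)-2-oxoethyl]-4-methoxybenzoyl}oxy)-2-methoxy-6-pentylbenzoate F11. Fukuyama coupling of F11 with 24 (PdCl2(PPh3)2, THF/toluene, rt) gives 26 without an acid chloride.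

## Further compounds

F1 | step 13 | prop-2-en-1-yl tert-butyl malonate | C=CCOC(=O)CC(=O)OC(C)(C)C
F2 | step 13 | prop-2-en-1-yl 2-(benzyloxy)-6-(2-tert-butoxy-2-oxoethyl)-4-methoxybenzoate | COc1cc(CC(=O)OC(C)(C)C)c(C(=O)OCC=C)c(OCc2ccccc2)c1
F3 | step 13 | 2-(benzyloxy)-6-(2-tert-butoxy-2-oxoethyl)-4-methoxybenzoic acid | COc1cc(CC(=O)OC(C)(C)C)c(C(=O)O)c(OCc2ccccc2)c1
F4 | step 9 | 1-methoxy-3,5-bis(methoxymethoxy)benzene | COCOc1cc(OC)cc(OCOC)c1
F5 | step 9 | 2-bromo-5-methoxy-1,3-bis(methoxymethoxy)benzene | COCOc1cc(OC)cc(OCOC)c1Br
F6 | step 9 | 2-bromo-5-methoxybenzene-1,3-diol | COc1cc(O)c(Br)c(O)c1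
F7 | step 9 | 3-(benzyloxy)-2-bromo-5-methoxyphenol | COc1cc(O)c(Br)c(OCc2ccccc2)c1
F8 | step 9 | [3-(benzyloxy)-2-bromo-5-methoxyphenoxy]trimethylsilane | COc1cc(O[Si](C)(C)C)c(Br)c(OCc2ccccc2)c1
F9 | step 9 | lithium 3-(benzyloxy)-5-methoxy-2-(trimethylsilyl)phenolate | COc1cc([O-])c([Si](C)(C)C)c(OCc2ccccc2)c1.[Li+]
F10 | step 11 | 3-hydroxy-5-methoxy-2-(trimethylsilyl)phenyl trifluoromethanesulfonate | COc1cc(O)c([Si](C)(C)C)c(OS(=O)(=O)C(F)(F)F)c1
F11 | step 15 | benzyl 4-({2-(benzyloxy)-6-[2-(ethylsulfanyl)-2-oxoethyl]-4-methoxybenzoyl}oxy)-2-methoxy-6-pentylbenzoate | CCSC(=O)Cc1cc(OC)cc(OCc2ccccc2)c1C(=O)Oc1cc(CCCCC)c(C(=O)OCc2ccccc2)c(OC)c1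
A1 | alternative 1 | 2,2-dimethyl-6-[2,4-dioxo-5-(2-pentyl-1,3-dioxolan-2-yl)pentyl]-4H-1,3-dioxin-4-one | CCCCCC1(CC(=O)CC(=O)CC2=CC(=O)OC(C)(C)O2)OCCO1
A2 | alternative 1 | 8-(2-pentyl-1,3-dioxolan-2-yl)oct-1-ene-1,3,5,7-tetrone | CCCCCC1(CC(=O)CC(=O)CC(=O)C=C=O)OCCO1
A3 | alternative 1 | benzyl 2-methoxy-6-pentyl-4-{[3,5,7-trioxo-8-(2-pentyl-1,3-dioxolan-2-yl)octanoyl]oxy}benzoate | CCCCCC1(CC(=O)CC(=O)CC(=O)CC(=O)Oc2cc(CCCCC)c(C(=O)OCc3ccccc3)c(OC)c2)OCCO1
A4 | alternative 1 | benzyl 4-({2,4-dihydroxy-6-[(2-pentyl-1,3-dioxolan-2-yl)methyl]benzoyl}oxy)-2-methoxy-6-pentylbenzoate | CCCCCC1(Cc2cc(O)cc(O)c2C(=O)Oc2cc(CCCCC)c(C(=O)OCc3ccccc3)c(OC)c2)OCCO1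
A5 | alternative 2 | 2-{[3,5-bis(benzyloxy)-2-iodophenyl]methyl}-2-pentyl-1,3-dioxolane | CCCCCC1(Cc2cc(OCc3ccccc3)cc(OCc3ccccc3)c2I)OCCO1
A6 | alternative 2 | tert-butyl 4-hydroxy-2-methoxy-6-pentylbenzoate | CCCCCc1cc(O)cc(OC)c1C(=O)OC(C)(C)C
A7 | alternative 2 | tert-butyl 4-({2,4-bis(benzyloxy)-6-[(2-pentyl-1,3-dioxolan-2-yl)methyl]benzoyl}oxy)-2-methoxy-6-pentylbenzoate | CCCCCC1(Cc2cc(OCc3ccccc3)cc(OCc3ccccc3)c2C(=O)Oc2cc(CCCCC)c(C(=O)OC(C)(C)C)c(OC)c2)OCCO1
A8 | alternative 3 | 1,3-bis(trimethylsilyloxy)cyclohexa-1,3-diene | C[Si](C)(C)OC1=CC(O[Si](C)(C)C)=CCC1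
A9 | alternative 3 | benzyl 2-methoxy-6-pentyl-4-{[4-(2-pentyl-1,3-dioxolan-2-yl)but-2-ynoyl]oxy}benzoate | CCCCCC1(CC#CC(=O)Oc2cc(CCCCC)c(C(=O)OCc3ccccc3)c(OC)c2)OCCO1
A10 | alternative 3 | benzyl 2-methoxy-6-pentyl-4-[({3-[(2-pentyl-1,3-dioxolan-2-yl)methyl]-1,5-bis(trimethylsilyloxy)bicyclo[2.2.2]octa-2,5-dien-2-yl}carbonyl)oxy]benzoate (racemic) | C[Si](C)(C)OC12CCC(C(O[Si](C)(C)C)=C1)C(CC1(CCCCC)OCCO1)=C2C(=O)Oc1cc(CCCCC)c(C(=O)OCc2ccccc2)c(OC)c1
A11 | alternative 3 | benzyl 2-methoxy-6-pentyl-4-({6-[(2-pentyl-1,3-dioxolan-2-yl)methyl]-2,4-bis(trimethylsilyloxy)benzoyl}oxy)benzoate | CCCCCC1(Cc2cc(O[Si](C)(C)C)cc(O[Si](C)(C)C)c2C(=O)Oc2cc(CCCCC)c(C(=O)OCc3ccccc3)c(OC)c2)OCCO1
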